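The drimane core (drimane numbering) is cut across ring B at C8–C9 and C5–C10. The retron is a Δ6-cyclohexene hidden in the C6-hydroxy-C7=C8-enal unit (α-epoxide, then β-elimination). One intramolecular Diels–Alder reaction of an acyclic (E)-enal/(E,E)-diene closes ring B as the cycloaddition ring and ring A as the tether ring. It sets C5, C8, C9 and the quaternary C10 at once. The step exploits the C1 acyloxy stereocentre next to C10: sitting equatorial in the chair-like C1–C4 tether, it dictates the face of attack. The precursor is a linear 3,7,7-trimethyldodeca-2,8,10-trienal that already carries the 4-methoxycinnamate and a silyl-protected C12 alcohol.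

Key step: step 8

Assumption: drimane numbering is used for the decalins and for the matching atoms of the open-chain precursors (chain atoms 1, 2, 3, 4, 5–7, 8–11, 12 = C11, C9, C10, C1, C2–C4, C5–C8, C12), and in step 5 the enantiomer of the valinol-derived ligand that directs attack to the Si face of aldehyde 6 is meant, both enantiomers being accessible.

Step 1
Reactants: 1 4,4-dimethyl-5-oxopentanenitrile; 2 triethyl (E)-4-phosphonocrotonate
Product: 3 ethyl (2E,4E)-8-cyano-6,6-dimethylocta-2,4-dienoate
Conditions: 2, LiN(SiMe3)2, THF, −78 °C; then 1, −78 → 0 °C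
Reagents that add atoms: none
Why: Vinylogous Horner–Wadsworth–Emmons olefination: the stabilised phosphonate anion attacks the non-enolisable neopentyl aldehyde through the carbon next to phosphorus, leaves the nitrile alone and should give the (2E,4E)-dienoate because elimination from the equilibrating adducts favours the E alkene.

Step 2
Reactants: 3 ethyl (2E,4E)-8-cyano-6,6-dimethylocta-2,4-dienoate
Product: 5 (5E,7E)-9-hydroxy-4,4-dimethylnona-5,7-dienal, via aluminium imine alkoxide 4 (not isolated)
Conditions: i-Bu2AlH (3.5 equiv), CH2Cl2, −78 °C; then aq. tartaric acid, 0 °C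
Reagents that add atoms: water, O
Why: Hydride reduction with i-Bu2AlH: two hydrides take the conjugated ester by 1,2-addition to the dienyl alkoxide, one hydride stops the nitrile at the N-aluminoimine stage, and mild acid then hydrolyses the imine to the C1 aldehyde.

Step 3
Reactants: 5 (5E,7E)-9-hydroxy-4,4-dimethylnona-5,7-dienal
Product: 6 (5E,7E)-9-(tert-butyldimethylsilyloxy)-4,4-dimethylnona-5,7-dienal
Conditions: TBSCl, imidazole, CH2Cl2, 0 °C → rt
Reagents that add atoms: tert-butyldimethylsilyl chloride, CC(C)(C)[Si](C)(C)Cl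
Why: Imidazole-promoted silylation of the only hydroxyl group masks C12–OH and keeps the diene electron-rich for the cycloaddition.

Step 4
Reactants: 7 but-2-yn-1-ol
Product: 10 (E)-3-iodobut-2-en-1-ol, via aluminium alkoxide 8 (not isolated), via alkenylzirconocene chloride 9 (not isolated)
Conditions: i-Bu2AlH (1 equiv), THF, 0 °C; Cp2ZrCl2/i-Bu2AlH (forms Cp2ZrHCl), 0 °C → rt; I2, −78 °C
Reagents that add atoms: iodine, II
Why: Hydrozirconation–iodinolysis: Cp2ZrHCl adds syn across the alkyne and places zirconium on the methyl-bearing carbon, remote from the bulky O-aluminium group, and I2 cleaves the C–Zr bond with retention, so iodine ends trans to CH2OH as the later C10=C9 geometry requires.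

Step 5
Reactants: 6 (5E,7E)-9-(tert-butyldimethylsilyloxy)-4,4-dimethylnona-5,7-dienal; 10 (E)-3-iodobut-2-en-1-ol
Product: 11 (2E,4R,8E,10E)-12-(tert-butyldimethylsilyloxy)-3,7,7-trimethyldodeca-2,8,10-triene-1,4-diol
Conditions: CrCl2 (10 mol %), 4-isopropyl-2-[2-(methanesulfonamido)-3-methylphenyl]-4,5-dihydrooxazole (single enantiomer, 11 mol %), 1,8-bis(dimethylamino)naphthalene (11 mol %), NiCl2(2,9-dimethyl-1,10-phenanthroline) (2 mol %), Mn powder, Cp2ZrCl2, LiCl, MeCN, rt
Reagents that add atoms: none
Why: Catalytic asymmetric Nozaki–Hiyama–Kishi coupling: zerovalent nickel inserts into the C–I bond with retention, transmetallation gives an alkenylchromium species held by the chiral sulfonamide ligand, and this adds only to the aldehyde, on its Si face, which sets C1 as R while the free hydroxyl, the diene and the silyl ether are tolerated.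

Step 6
Reactants: 11 (2E,4R,8E,10E)-12-(tert-butyldimethylsilyloxy)-3,7,7-trimethyldodeca-2,8,10-triene-1,4-diol
Product: 12 (2E,4R,8E,10E)-12-(tert-butyldimethylsilyloxy)-4-hydroxy-3,7,7-trimethyldodeca-2,8,10-trienal
Conditions: TEMPO (10 mol %), PhI(OAc)2 (1.1 equiv), CH2Cl2, rt
Reagents that add atoms: none
Why: Oxoammonium (TEMPO) oxidation is much faster for the unhindered primary allylic alcohol than for the secondary one next to the trisubstituted alkene, and the (E)-geometry rules out lactol formation and over-oxidation.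

Step 7
Reactants: 12 (2E,4R,8E,10E)-12-(tert-butyldimethylsilyloxy)-4-hydroxy-3,7,7-trimethyldodeca-2,8,10-trienal; 13 (E)-4-methoxycinnamic acid
Product: 14 (2E,4R,8E,10E)-12-(tert-butyldimethylsilyloxy)-3,7,7-trimethyl-1-oxododeca-2,8,10-trien-4-yl (E)-3-(4-methoxyphenyl)prop-2-enoate
Conditions: DCC, DMAP (cat.), CH2Cl2, 0 °C → rt
Reagents that add atoms: none
Why: Steglich esterification acylates the secondary allylic alcohol under neutral conditions with retention at C1, since the C1–O bond is not touched.

Step 8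
Reactants: 14 (2E,4R,8E,10E)-12-(tert-butyldimethylsilyloxy)-3,7,7-trimethyl-1-oxododeca-2,8,10-trien-4-yl (E)-3-(4-methoxyphenyl)prop-2-enoate
Product: 15 1β-[(E)-4-methoxycinnamoyloxy]-12-(tert-butyldimethylsilyloxy)drim-6-en-11-al (trans-decalin; 5α-H; 8β-CH2OTBS; 9β-CHO; 10β-CH3)
Conditions: Me2AlCl (2.2 equiv), CH2Cl2, −78 → −20 °C
Reagents that add atoms: none
Why: Me2AlCl binds the formyl oxygen and lowers the LUMO of the C9=C10 enal, which adds suprafacially to the s-cis C5=C6–C7=C8 diene in a concerted, asynchronous [4+2] cycloaddition that makes C8–C9 and C5–C10 together and leaves the new alkene at C6=C7. The closest known reaction type is the Lewis acid promoted type 1 intramolecular Diels–Alder reaction of 2,8,10-trienals (1,7,9-decatriene class) to trans-fused octalins. Ring B closes as the six-membered cycloaddition ring (4π + 2π) and ring A as the fused six-membered ring formed by the four-carbon tether C1–C4 in a chair-like array. The cis pair C10-methyl/C9-formyl follows from the (E)-enal, the cis pair C4/C12 on C5 and C8 from the (E,E)-diene, and the trans ring fusion (5α-H, 10β-methyl) with 8β-CH2OTBS from the endo position of the aluminium-bound formyl group. The absolute sense comes from C1: the acyloxy group sits equatorial and anti to the forming C5–C10 bond, with C1–H close to the alkene plane, so the diene reaches the face that gives the 1β-O/10β-methyl relationship. The step needs endo over exo selectivity, which the Lewis acid should secure, and periselectivity over the cinnamate alkene, which its much longer ester-containing tether and weaker activation should secure.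

Step 9
Reactants: 15 1β-[(E)-4-methoxycinnamoyloxy]-12-(tert-butyldimethylsilyloxy)drim-6-en-11-al
Product: 16 1β-[(E)-4-methoxycinnamoyloxy]-12-(tert-butyldimethylsilyloxy)drim-6-en-11-ol
Conditions: NaBH4, THF/MeOH, −20 °C; AcOH quench
Reagents that add atoms: none
Why: Chemoselective borohydride 1,2-reduction of the aldehyde at low temperature leaves the cinnamate, the alkene and the silyl ether intact, keeps C9 unchanged, and removes the risk of lactol formation and of Baeyer–Villiger attack in the following steps.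

Step 10
Reactants: 16 1β-[(E)-4-methoxycinnamoyloxy]-12-(tert-butyldimethylsilyloxy)drim-6-en-11-ol
Product: 17 6α,7α-epoxy-1β-[(E)-4-methoxycinnamoyloxy]-12-(tert-butyldimethylsilyloxy)drimane-11-ol
Conditions: mCPBA, NaHCO3, CH2Cl2, 0 °C
Reagents that add atoms: 3-chloroperoxybenzoic acid, OOC(=O)c1cccc(Cl)c1
Why: Prilezhaev epoxidation: the β face of C6=C7 is shielded by the axial C10 and 4β methyl groups and by the pseudoaxial 8β-CH2OTBS group, so the peracid should attack from the α face and set the C6–O bond α, while the electron-poor cinnamate alkene reacts far more slowly.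

Step 11
Reactants: 17 6α,7α-epoxy-1β-[(E)-4-methoxycinnamoyloxy]-12-(tert-butyldimethylsilyloxy)drimane-11-ol
Product: 18 6α,7α-epoxy-1β-[(E)-4-methoxycinnamoyloxy]drimane-11,12-diol
Conditions: Et3N·3HF, THF, rt
Reagents that add atoms: none
Why: Fluoride-induced cleavage of the primary silyl ether with a nearly neutral HF source should spare the epoxide and avoid a base-induced shift of the cinnamoyl group from O1 to the nearby O11.

Step 12
Reactants: 18 6α,7α-epoxy-1β-[(E)-4-methoxycinnamoyloxy]drimane-11,12-diol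
Product: 20 1β-[(E)-4-methoxycinnamoyloxy]-6α-hydroxydrim-7-ene-11,12-dial (target), via epoxy dialdehyde 19 (not isolated)
Conditions: (COCl)2 (2.4 equiv), DMSO, CH2Cl2, −78 °C; Et3N (excess), −78 → 0 °C
Reagents that add atoms: none
Why: Swern oxidation activates both primary alcohols as alkoxysulfonium ions before base is added, so the dialdehyde forms without a lactol detour, and the excess Et3N then removes the C8 proton next to the new C12 aldehyde so that the enolate expels the C7–O bond of the epoxide (E1cB), which gives the C7=C8 enal and frees the 6α-hydroxyl with its configuration retained.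

Compound list
1 | 4,4-dimethyl-5-oxopentanenitrile | N#CCCC(C)(C)C=O | starting material
2 | triethyl (E)-4-phosphonocrotonate | CCOC(=O)/C=C/CP(=O)(OCC)OCC | starting material
3 | ethyl (2E,4E)-8-cyano-6,6-dimethylocta-2,4-dienoate | CCOC(=O)/C=C/C=C/C(C)(C)CCC#N | intermediate
4 | N,O-bis(diisobutylaluminium) derivative of (5E,7E)-9-hydroxy-4,4-dimethylnona-5,7-dienal imine | CC(C)C[Al](CC(C)C)N=CCCC(C)(C)/C=C/C=C/CO[Al](CC(C)C)CC(C)C | intermediate
5 | (5E,7E)-9-hydroxy-4,4-dimethylnona-5,7-dienal | O=CCCC(C)(C)/C=C/C=C/CO | intermediate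
6 | (5E,7E)-9-(tert-butyldimethylsilyloxy)-4,4-dimethylnona-5,7-dienal | O=CCCC(C)(C)/C=C/C=C/CO[Si](C)(C)C(C)(C)C | intermediate
7 | but-2-yn-1-ol | CC#CCO | starting material
8 | (but-2-yn-1-yloxy)diisobutylaluminium | CC#CCO[Al](CC(C)C)CC(C)C | intermediate
9 | (E)-alkenylzirconocene chloride, zirconium on the methyl-bearing carbon and trans to the CH2O–Al group | C/C(=C\CO[Al](CC(C)C)CC(C)C)[Zr](Cl)(C1C=CC=C1)C1C=CC=C1 | intermediate
10 | (E)-3-iodobut-2-en-1-ol | C/C(I)=C\CO | intermediate
11 | (2E,4R,8E,10E)-12-(tert-butyldimethylsilyloxy)-3,7,7-trimethyldodeca-2,8,10-triene-1,4-diol | OC/C=C(C)/[C@H](O)CCC(C)(C)/C=C/C=C/CO[Si](C)(C)C(C)(C)C | intermediate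
12 | (2E,4R,8E,10E)-12-(tert-butyldimethylsilyloxy)-4-hydroxy-3,7,7-trimethyldodeca-2,8,10-trienal | O=C/C=C(C)/[C@H](O)CCC(C)(C)/C=C/C=C/CO[Si](C)(C)C(C)(C)C | intermediate
13 | (E)-4-methoxycinnamic acid | COc1ccc(/C=C/C(=O)O)cc1 | starting material
14 | (2E,4R,8E,10E)-12-(tert-butyldimethylsilyloxy)-3,7,7-trimethyl-1-oxododeca-2,8,10-trien-4-yl (E)-3-(4-methoxyphenyl)prop-2-enoate | COc1ccc(/C=C/C(=O)O[C@@H](/C(C)=C/C=O)CCC(C)(C)/C=C/C=C/CO[Si](C)(C)C(C)(C)C)cc1 | intermediate
15 | 1β-[(E)-4-methoxycinnamoyloxy]-12-(tert-butyldimethylsilyloxy)drim-6-en-11-al (5α-H, 8α-H, 9α-H, 10β-CH3) | COc1ccc(/C=C/C(=O)O[C@@H]2CCC(C)(C)[C@@H]3C=C[C@H](CO[Si](C)(C)C(C)(C)C)[C@H](C=O)[C@@]23C)cc1 | intermediate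
16 | 1β-[(E)-4-methoxycinnamoyloxy]-12-(tert-butyldimethylsilyloxy)drim-6-en-11-ol | COc1ccc(/C=C/C(=O)O[C@@H]2CCC(C)(C)[C@@H]3C=C[C@H](CO[Si](C)(C)C(C)(C)C)[C@H](CO)[C@@]23C)cc1 | intermediate
17 | 6α,7α-epoxy-1β-[(E)-4-methoxycinnamoyloxy]-12-(tert-butyldimethylsilyloxy)drimane-11-ol | COc1ccc(/C=C/C(=O)O[C@@H]2CCC(C)(C)[C@@H]3[C@H]4O[C@H]4[C@H](CO[Si](C)(C)C(C)(C)C)[C@H](CO)[C@@]23C)cc1 | intermediate
18 | 6α,7α-epoxy-1β-[(E)-4-methoxycinnamoyloxy]drimane-11,12-diol | COc1ccc(/C=C/C(=O)O[C@@H]2CCC(C)(C)[C@@H]3[C@H]4O[C@H]4[C@H](CO)[C@H](CO)[C@@]23C)cc1 | intermediate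
19 | 6α,7α-epoxy-1β-[(E)-4-methoxycinnamoyloxy]drimane-11,12-dial | COc1ccc(/C=C/C(=O)O[C@@H]2CCC(C)(C)[C@@H]3[C@H]4O[C@H]4[C@H](C=O)[C@H](C=O)[C@@]23C)cc1 | intermediate
20 | 1β-[(E)-4-methoxycinnamoyloxy]-6α-hydroxydrim-7-ene-11,12-dial (CNP0283080.1) | COc1ccc(/C=C/C(=O)O[C@@H]2CCC(C)(C)[C@@H]3[C@@H](O)C=C(C=O)[C@H](C=O)[C@@]23C)cc1 | target

Total steps: 12. Longest linear sequence: 11 (steps 1–3 and 5–12).

Steps most likely to fail

Step 8. Endo and facial selectivity may erode, because the endo array pushes the C10 methyl under the diene and builds the 1,3-diaxial contact between the C10 and 4β methyl groups. The β,β-disubstituted enal may also react so slowly that Lewis acid induced ionisation of the dienylic silyl ether takes over. The fallback replaces the neutral enal complex by a cationic dienophile (ionic Diels–Alder reaction of an enal acetal). It sets out from 14. Treatment with 1,2-bis(trimethylsilyloxy)ethane and catalytic TMSOTf in CH2Cl2 at −78 °C should give the 1,3-dioxolane of the trienal F6. More TMSOTf (−78 → −40 °C) should open the acetal reversibly to the alkoxyallyl cation. This cation should cycloadd at much lower temperature through the same endo, chair-like array and reclose to the decalin dioxolane F7. Transacetalisation with catalytic I2 in acetone, which spares the silyl ether, returns to the route at 15.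

Step 5. Facial discrimination at an unbranched aliphatic aldehyde may be insufficient, or turnover may be sluggish because the free hydroxyl of 10 binds the metals. The fallback sets C1 by reagent-controlled ketone reduction instead of by the C–C bond formation. It sets out from 6 and 10.
- Iodide 10 is silylated (Et3SiCl, imidazole) to (E)-triethyl[(3-iodobut-2-en-1-yl)oxy]silane F1.
- t-BuLi in Et2O at −78 °C gives the alkenyllithium F2, which adds to 6 to give the racemic allylic alcohol F3.
- Dess–Martin periodinane gives the enone F4.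
- Corey–Bakshi–Shibata reduction with the (S)-2-methyl-oxazaborolidine and catecholborane (toluene, −78 °C, alkenyl group as the large substituent) should give the (R)-allylic alcohol F5.
- PPTS in MeOH at 0 °C removes the triethylsilyl group selectively and returns to the route at 11.

Step 12. Three things may go wrong:
- Residual activated DMSO may oxidise the newly freed C6 hydroxyl.
- A lactol may form if the two alcohols are not activated at the same time.
- The amine may epimerise C9 once both aldehydes are present.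

The fallback keeps C11 at the aldehyde level, masked as an acetal. Only C12 is then oxidised, and C9 has no acidic proton during the base step. It sets out from 15.
- MeOSiMe3 and catalytic TMSOTf (CH2Cl2, −78 °C) give the C11 dimethyl acetal F8.
- mCPBA/NaHCO3 gives the 6α,7α-epoxide F9.
- Et3N·3HF gives the primary alcohol F10.
- Dess–Martin periodinane/NaHCO3 gives the isolable epoxy aldehyde F11.
- After removal of the oxidant, Et3N in CH2Cl2 opens F11 to the 6α-hydroxy enal acetal F12.
- PPTS in wet acetone hydrolyses the acetal and returns to the route at 20.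

Further compounds
F1 | step 5 | (E)-triethyl[(3-iodobut-2-en-1-yl)oxy]silane | C/C(I)=C\CO[Si](CC)(CC)CC
F2 | step 5 | (Z)-4-(triethylsilyloxy)but-2-en-2-yllithium | C/C([Li])=C\CO[Si](CC)(CC)CC
F3 | step 5 | racemic (2E,8E,10E)-12-(tert-butyldimethylsilyloxy)-3,7,7-trimethyl-1-(triethylsilyloxy)dodeca-2,8,10-trien-4-ol | CC[Si](CC)(CC)OC/C=C(C)/C(O)CCC(C)(C)/C=C/C=C/CO[Si](C)(C)C(C)(C)C
F4 | step 5 | (2E,8E,10E)-12-(tert-butyldimethylsilyloxy)-3,7,7-trimethyl-1-(triethylsilyloxy)dodeca-2,8,10-trien-4-one | CC[Si](CC)(CC)OC/C=C(C)/C(=O)CCC(C)(C)/C=C/C=C/CO[Si](C)(C)C(C)(C)C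
F5 | step 5 | (2E,4R,8E,10E)-12-(tert-butyldimethylsilyloxy)-3,7,7-trimethyl-1-(triethylsilyloxy)dodeca-2,8,10-trien-4-ol | CC[Si](CC)(CC)OC/C=C(C)/[C@H](O)CCC(C)(C)/C=C/C=C/CO[Si](C)(C)C(C)(C)C
F6 | step 8 | 1,3-dioxolane acetal of trienal 14 | COc1ccc(/C=C/C(=O)O[C@@H](/C(C)=C/C2OCCO2)CCC(C)(C)/C=C/C=C/CO[Si](C)(C)C(C)(C)C)cc1
F7 | step 8 | 1,3-dioxolane acetal of decalin aldehyde 15 | COc1ccc(/C=C/C(=O)O[C@@H]2CCC(C)(C)[C@@H]3C=C[C@H](CO[Si](C)(C)C(C)(C)C)[C@H](C4OCCO4)[C@@]23C)cc1
F8 | step 12 | C11 dimethyl acetal of 15 | COc1ccc(/C=C/C(=O)O[C@@H]2CCC(C)(C)[C@@H]3C=C[C@H](CO[Si](C)(C)C(C)(C)C)[C@H](C(OC)OC)[C@@]23C)cc1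
F9 | step 12 | 6α,7α-epoxide of F8 | COc1ccc(/C=C/C(=O)O[C@@H]2CCC(C)(C)[C@@H]3[C@H]4O[C@H]4[C@H](CO[Si](C)(C)C(C)(C)C)[C@H](C(OC)OC)[C@@]23C)cc1
F10 | step 12 | 6α,7α-epoxy C11 dimethyl acetal with free C12 alcohol | COc1ccc(/C=C/C(=O)O[C@@H]2CCC(C)(C)[C@@H]3[C@H]4O[C@H]4[C@H](CO)[C@H](C(OC)OC)[C@@]23C)cc1
F11 | step 12 | 6α,7α-epoxy C12 aldehyde C11 dimethyl acetal | COc1ccc(/C=C/C(=O)O[C@@H]2CCC(C)(C)[C@@H]3[C@H]4O[C@H]4[C@H](C=O)[C@H](C(OC)OC)[C@@]23C)cc1
F12 | step 12 | C11 dimethyl acetal of target 20 | COc1ccc(/C=C/C(=O)O[C@@H]2CCC(C)(C)[C@@H]3[C@@H](O)C=C(C=O)[C@H](C(OC)OC)[C@@]23C)cc1
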